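The route rests on cutting the side chain between the acyl carbon C1′ and C2′. The key step exploits ring carbon C2 of the cyclohexane-1,3-dione ring, which lies between the carbonyl carbons C1 and C3. Carried on C2 as a CS2-derived bis(methylsulfanyl)methylidene group, C1′ is a doubly activated, non-enolisable acceptor already at the carboxylic acid oxidation level. One copper-catalysed addition–elimination of the (11Z,13E)-pentadecadienyl Grignard reagent forms C1′–C2′ and pauses at an inert 1,3-diketonate, so no second addition should occur. The precursor is the (S)-4-silyloxy ketene dithioacetal; hydrolysis of the resulting vinylogous thioester then reveals the triketone.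

Key step: step 7

Assumption: for the cyclic sodium enolate 4 the (−)-(2S,8aR)-oxaziridine is taken to deliver oxygen to the face that gives the (S)-carbinol; should the sense prove opposite, the (+)-(2R,8aS)-enantiomer is used in the same way.

Step 1
Reactants: 1 cyclohexane-1,3-dione; 2 carbon disulfide
Product: 3 2-[bis(methylsulfanyl)methylidene]cyclohexane-1,3-dione
Conditions: K2CO3, DMF, 0 °C; CS2; then MeI, 0 °C → rt
Reagents that add atoms: iodomethane, CI
Why: The C2 carbanion of the dione adds to CS2 and the dithiocarboxylate is S-methylated twice (ketene dithioacetal formation from an active methylene compound), which places the future acyl carbon on ring carbon C2.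

Step 2
Reactants: 3 2-[bis(methylsulfanyl)methylidene]cyclohexane-1,3-dione
Product: 5 (S)-2-[bis(methylsulfanyl)methylidene]-4-hydroxycyclohexane-1,3-dione, via sodium enolate 4 (not isolated)
Conditions: NaN(SiMe3)2, THF, −78 °C; then (−)-(2S,8aR)-10-(camphorylsulfonyl)oxaziridine, −78 °C; aq. NH4Cl; recrystallisation
Reagents that add atoms: (−)-(2S,8aR)-10-(camphorylsulfonyl)oxaziridine, O=S1(=O)C[C@]23CC[C@H](C2(C)C)C[C@]3(O4)N14
Why: Davis oxidation, in which kinetic α′-deprotonation (C4 and C6 of 3 are equivalent) is followed by oxygen transfer from the enantiopure N-sulfonyloxaziridine, whose camphor skeleton differentiates the two enolate faces (reagent control) and should set the (S)-carbinol, with recrystallisation intended to raise the enantiomeric purity.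

Step 3
Reactants: 5 (S)-2-[bis(methylsulfanyl)methylidene]-4-hydroxycyclohexane-1,3-dione
Product: 6 (S)-2-[bis(methylsulfanyl)methylidene]-4-[(triethylsilyl)oxy]cyclohexane-1,3-dione
Conditions: Et3SiOTf, 2,6-lutidine, CH2Cl2, −78 °C
Reagents that add atoms: triethylsilyl trifluoromethanesulfonate, CC[Si](CC)(CC)OS(=O)(=O)C(F)(F)F
Why: O-silylation of the secondary alcohol with a silyl triflate and a non-nucleophilic base (silyl ether protection) removes the only acidic proton before the organometallic step and does not touch the stereocenter.

Step 4
Reactants: 7 11-bromoundecan-1-ol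
Product: 8 (11-hydroxyundecyl)triphenylphosphonium bromide
Conditions: PPh3, MeCN, reflux
Reagents that add atoms: triphenylphosphine, c1ccc(cc1)P(c1ccccc1)c1ccccc1
Why: SN2 quaternisation of the phosphine by the primary bromide (phosphonium salt formation) tolerates the free hydroxyl group.

Step 5
Reactants: 8 (11-hydroxyundecyl)triphenylphosphonium bromide; 9 (E)-but-2-enal
Product: 11 (11Z,13E)-pentadeca-11,13-dien-1-ol, via ylide alkoxide 10 (not isolated)
Conditions: NaN(SiMe3)2 (2.1 equiv), THF, −78 → 0 °C; then 9, −78 °C → rt; aq. NH4Cl; AgNO3-impregnated silica gel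
Reagents that add atoms: none
Why: Wittig reaction of a non-stabilised ylide under lithium-free conditions, which should form the new C11=C12 bond with Z geometry through the kinetically favoured cis-oxaphosphetane while the E geometry of the enal is carried over unchanged.

Step 6
Reactants: 11 (11Z,13E)-pentadeca-11,13-dien-1-ol
Product: 12 (2E,4Z)-15-bromopentadeca-2,4-diene
Conditions: CBr4, PPh3, CH2Cl2, 0 °C
Reagents that add atoms: carbon tetrabromide, BrC(Br)(Br)Br
Why: The Appel reaction converts the primary alcohol into the bromide under neutral conditions that should leave the conjugated diene and its geometry untouched.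

Step 7
Reactants: 12 (2E,4Z)-15-bromopentadeca-2,4-diene; 6 (S)-2-[bis(methylsulfanyl)methylidene]-4-[(triethylsilyl)oxy]cyclohexane-1,3-dione
Product: 15 (S)-2-[(12Z,14E)-1-(methylsulfanyl)hexadeca-12,14-dien-1-ylidene]-4-[(triethylsilyl)oxy]cyclohexane-1,3-dione, via Grignard reagent 13 (not isolated), via diketonate adduct 14 (not isolated)
Conditions: Mg, THF, 40 °C; then 13 added slowly to 6 and CuBr·SMe2 (10 mol %), THF, −78 → 0 °C; aq. NH4Cl
Reagents that add atoms: none
Why: Magnesium insertion gives the primary Grignard reagent 13, which transmetalates to an alkylcopper species (monovalent copper) and adds in conjugate fashion to the exocyclic bis(methylsulfanyl)methylidene carbon of 6, the β-carbon shared by the C1 and C3 enone systems, to give the magnesium 1,3-diketonate 14; on warming, 14 expels methanethiolate (E1cB) and the vinylogous thioester 15 results, so the C1′–C2′ bond is made by conjugate addition–elimination (vinylic substitution). The closest known reaction type is the organocuprate addition–elimination on α-oxo ketene dithioacetals that gives β-alkylsulfanyl enones. No ring is closed and no stereocenter is created; the exocyclic double bond of 15 may form as either isomer, and both converge in step 8. The step needs 1,4- over 1,2-addition and single over double displacement: the two flanking carbonyls make the exocyclic carbon far more electrophilic than the sulfur-deactivated ketone carbons, and the anionic diketonate 14 is inert to further nucleophile, which under slow inverse addition with only a slight excess is consumed before 14 eliminates. The C4 stereocenter should survive because the weakly basic organocopper species does not enolise the α-silyloxy ketone at low temperature, and the remote (11Z,13E)-diene is inert.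

Step 8
Reactants: 15 (S)-2-[(12Z,14E)-1-(methylsulfanyl)hexadeca-12,14-dien-1-ylidene]-4-[(triethylsilyl)oxy]cyclohexane-1,3-dione
Product: 17 (6S)-2-[(12Z,14E)-hexadeca-12,14-dienoyl]-3,6-dihydroxycyclohex-2-en-1-one (CNP0144157.1), via silyl-protected triketonate 16 (not isolated)
Conditions: LiOH, THF/H2O, 0 °C; then 1 M HCl, rt
Reagents that add atoms: lithium hydroxide (hydroxide oxygen), [Li+].[OH-]
Why: Hydroxide adds to the vinylogous thioester carbon of either double-bond isomer and methanethiolate is expelled (addition–elimination, vinylic substitution) to give the triketonate 16, whose delocalised anion protects C4 from enolisation, and acidification then protonates it and cleaves the triethylsilyl ether (acid-catalysed desilylation) without touching the diene.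

Compound list
1 | cyclohexane-1,3-dione | O=C1CCCC(=O)C1 | starting material
2 | carbon disulfide | S=C=S | starting material
3 | 2-[bis(methylsulfanyl)methylidene]cyclohexane-1,3-dione | CSC(SC)=C1C(=O)CCCC1=O | intermediate
4 | sodium 6-[bis(methylsulfanyl)methylidene]-5-oxocyclohex-1-en-1-olate (sodium enolate of 3, not isolated) | CSC(SC)=C1C(=O)CCC=C1[O-].[Na+] | intermediate
5 | (S)-2-[bis(methylsulfanyl)methylidene]-4-hydroxycyclohexane-1,3-dione | CSC(SC)=C1C(=O)CC[C@H](O)C1=O | intermediate
6 | (S)-2-[bis(methylsulfanyl)methylidene]-4-[(triethylsilyl)oxy]cyclohexane-1,3-dione | CSC(SC)=C1C(=O)CC[C@H](O[Si](CC)(CC)CC)C1=O | intermediate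
7 | 11-bromoundecan-1-ol | OCCCCCCCCCCCBr | starting material
8 | (11-hydroxyundecyl)triphenylphosphonium bromide | OCCCCCCCCCCC[P+](c1ccccc1)(c1ccccc1)c1ccccc1.[Br-] | intermediate
9 | (E)-but-2-enal | C/C=C/C=O | starting material
10 | sodium 11-(triphenyl-λ5-phosphanylidene)undecan-1-olate (ylide alkoxide, not isolated) | [O-]CCCCCCCCCCC=P(c1ccccc1)(c1ccccc1)c1ccccc1.[Na+] | intermediate
11 | (11Z,13E)-pentadeca-11,13-dien-1-ol | C/C=C/C=C\CCCCCCCCCCO | intermediate
12 | (2E,4Z)-15-bromopentadeca-2,4-diene | C/C=C/C=C\CCCCCCCCCCBr | intermediate
13 | [(11Z,13E)-pentadeca-11,13-dien-1-yl]magnesium bromide (not isolated) | C/C=C/C=C\CCCCCCCCCC[Mg]Br | intermediate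
14 | bromomagnesium enolate of (4S)-2-[(12Z,14E)-1,1-bis(methylsulfanyl)hexadeca-12,14-dien-1-yl]-4-[(triethylsilyl)oxy]cyclohexane-1,3-dione (not isolated) | C/C=C/C=C\CCCCCCCCCCC(SC)(SC)C1=C(O[Mg]Br)CC[C@H](O[Si](CC)(CC)CC)C1=O | intermediate
15 | (S)-2-[(12Z,14E)-1-(methylsulfanyl)hexadeca-12,14-dien-1-ylidene]-4-[(triethylsilyl)oxy]cyclohexane-1,3-dione (exocyclic double-bond geometry left open) | C/C=C/C=C\CCCCCCCCCCC(SC)=C1C(=O)CC[C@H](O[Si](CC)(CC)CC)C1=O | intermediate
16 | lithium enolate of (4S)-2-[(12Z,14E)-hexadeca-12,14-dienoyl]-4-[(triethylsilyl)oxy]cyclohexane-1,3-dione (not isolated) | C/C=C/C=C\CCCCCCCCCCC(=O)C1=C([O-])CC[C@H](O[Si](CC)(CC)CC)C1=O.[Li+] | intermediate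
17 | (6S)-2-[(12Z,14E)-hexadeca-12,14-dienoyl]-3,6-dihydroxycyclohex-2-en-1-one, enol tautomer of the (4S)-2-acyl-4-hydroxycyclohexane-1,3-dione (CNP0144157.1) | C/C=C/C=C\CCCCCCCCCCC(=O)C1=C(O)CC[C@H](O)C1=O | target

Total step count: 8 steps.
Longest linear sequence: 5 steps (steps 1, 2, 3, 7, 8; the chain branch, steps 4, 5, 6, 7, 8, is equally long).

Steps most likely to fail

Step 2. The oxygen transfer to the flat cyclic enolate may discriminate its two faces poorly or in the opposite sense, and the α-hydroxy ketone may be enolised and oxidised further while base is still present. The fallback sets out from 3 and comes back at 5. Compound 3 is hydroxylated without a chiral reagent (NaN(SiMe3)2, then racemic 3-phenyl-2-(phenylsulfonyl)oxaziridine, THF, −78 °C) to racemic 2-[bis(methylsulfanyl)methylidene]-4-hydroxycyclohexane-1,3-dione F1. F1 is then resolved by lipase-catalysed transesterification (immobilised Candida antarctica lipase B, vinyl acetate, MTBE). The (R)-enantiomer is expected to be acylated to (R)-4-acetoxy-2-[bis(methylsulfanyl)methylidene]cyclohexane-1,3-dione F2, which is removed by chromatography, while the unreacted (S)-alcohol 5 goes on to step 3. The configuration of the recovered alcohol would be secured by Mosher ester analysis before it is carried forward.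

Step 7. The remaining methylsulfanyl group may be displaced by a second equivalent of the nucleophile, the Grignard reagent may add to a ring carbonyl or enolise the ring ketones, and homocoupling may compete during magnesium insertion. The fallback sets out from 12 (with 6) and comes back at 15. Zinc insertion into 12 (Zn dust, LiCl, THF) gives [(11Z,13E)-pentadeca-11,13-dien-1-yl]zinc bromide F3. F3 is coupled with 6 under palladium catalysis (Pd(OAc)2, SPhos, THF, rt): zerovalent palladium inserts into one C–S bond, and transmetalation and reductive elimination follow (desulfitative Negishi-type coupling). The same bond is then made by cross-coupling of a much less basic organometallic instead of by conjugate addition.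

Step 5. Z selectivity at C11=C12 may be eroded through equilibration of the oxaphosphetane intermediates or isomerisation during purification, leaving diene isomers that are hard to remove. The fallback sets out from 7 and comes back at 11. Kornblum oxidation of 7 (DMSO, NaHCO3, 130 °C) gives 11-hydroxyundecanal F4. Stork–Zhao olefination ((iodomethyl)triphenylphosphonium iodide, NaN(SiMe3)2, THF/DMPU, −78 °C) converts F4 into (Z)-12-iodododec-11-en-1-ol F5. Suzuki–Miyaura coupling of F5 with (E)-prop-1-enylboronic acid (Pd(PPh3)4, K3PO4, THF/H2O) proceeds with retention at both alkenes and should give 11 with both geometries fixed by the coupling partners.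

Further compounds
F1 | step 2 | racemic 2-[bis(methylsulfanyl)methylidene]-4-hydroxycyclohexane-1,3-dione | CSC(SC)=C1C(=O)CCC(O)C1=O
F2 | step 2 | (R)-4-acetoxy-2-[bis(methylsulfanyl)methylidene]cyclohexane-1,3-dione | CSC(SC)=C1C(=O)CC[C@@H](OC(C)=O)C1=O
F3 | step 7 | [(11Z,13E)-pentadeca-11,13-dien-1-yl]zinc bromide | C/C=C/C=C\CCCCCCCCCC[Zn]Br
F4 | step 5 | 11-hydroxyundecanal | O=CCCCCCCCCCCO
F5 | step 5 | (Z)-12-iodododec-11-en-1-ol | OCCCCCCCCCC/C=C\I
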